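**Retrosynthetic overview**

1. Target 36 ⇐ triol 35 ⇐ protected bicycle 34; only acid deprotection and acetylation of the two non-tertiary hydroxyls follow ring closure.
2. Ring B (C5–C10) is closed last through the C9–C10 bond by a 6-exo reductive Heck cyclisation of alkenyl iodide 31 (C10–I onto the C9=C20 methylidene). The enabling feature is that C10 of the ring-A alkene C1=C10 is bonded to the quaternary C9 of ring B, which carries a methyl (C20) and no hydrogen.
3. 31 ⇐ Weinreb amide 17 + Grignard reagent 29 (C9–C11 bond), then methylenation of C9; the C8 stereocentre comes from an Evans alkylation (C7–C8 bond).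
4. Ring A is present from the start in (R)-Hajos–Parrish ketone 1: α-iodination, Luche reduction and reductive 1,3-transposition set H5 and the C1=C10 iodoalkene. The five-membered ring of 1 is a temporary ring, cut at C18–C7 by enol-ether ozonolysis to release the C4 ester and the C6–C7 arm.
5. Side chain 28 (C11–C16) ⇐ 4-(benzyloxy)but-1-yne by carboalumination, Sharpless epoxidation and Payne opening (C13, C14).

Key step: step 21

Remark: halimane numbering is used for every intermediate (ring A = C1–C5 and C10; ring B = C5–C10; C18 = ester carbon and C19 = methyl on C4; C17 = methyl on C8; C20 = methyl on C9; C11–C16 = side chain); β is the face of the C19 methyl, on which the target has the C11 chain, and α the face of H5, the C17 methyl and the C20 methyl; (R)-(−)-Hajos–Parrish ketone is taken as a purchasable compound.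

**Route**

Step 1
Reactants: 1 (R)-(−)-Hajos–Parrish ketone
Product: 2 (7aR)-4-iodo-7a-methyl-2,3,7,7a-tetrahydro-1H-indene-1,5(6H)-dione
Conditions: I2, pyridine, DMAP (cat.), CH2Cl2, rt
Reagents that add atoms: iodine, [I][I]
Why: Iodine–pyridine α-iodination of a cyclic enone (conjugate addition of the amine, iodination of the enolate, elimination) should place iodine only at C10, the α-carbon of the enone, and creates no stereocentre.

Step 2
Reactants: 2 (7aR)-4-iodo-7a-methyl-2,3,7,7a-tetrahydro-1H-indene-1,5(6H)-dione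
Product: 3 (1R,5R,7aR)-4-iodo-7a-methyl-2,3,5,6,7,7a-hexahydro-1H-indene-1,5-diol
Conditions: NaBH4, CeCl3·7H2O, MeOH, −40 → 0 °C
Reagents that add atoms: none
Why: Luche reduction should give clean 1,2-reduction of the iodoenone with hydride entering axially on the α-face, opposite the angular methyl, so that the C1 hydroxyl is β; the cyclopentanone is reduced as well and is restored in step 4.

Step 3
Reactants: 3 (1R,5R,7aR)-4-iodo-7a-methyl-2,3,5,6,7,7a-hexahydro-1H-indene-1,5-diol
Product: 6 (1R,3aS,7aR)-4-iodo-7a-methyl-2,3,3a,6,7,7a-hexahydro-1H-inden-1-ol, via sulfonylhydrazine adduct 4 (not isolated), via allylic diazene 5 (not isolated)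
Conditions: 2-nitrobenzenesulfonylhydrazide, PPh3, DEAD, THF, −30 °C → rt
Reagents that add atoms: none
Why: Mitsunobu displacement of the allylic hydroxyl by the sulfonylhydrazide with inversion, loss of 2-nitrobenzenesulfinic acid and retro-ene loss of N2 from diazene 5 (reductive 1,3-transposition of an allylic alcohol) should deliver hydrogen suprafacially to the α-face of C5 and move the alkene to C1=C10, which sets H5 trans to the C4 methyl, while the neopentyl-type cyclopentanol is too hindered to enter the Mitsunobu step.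

Step 4
Reactants: 6 (1R,3aS,7aR)-4-iodo-7a-methyl-2,3,3a,6,7,7a-hexahydro-1H-inden-1-ol
Product: 7 (3aS,7aR)-4-iodo-7a-methyl-2,3,3a,6,7,7a-hexahydro-1H-inden-1-one
Conditions: Dess–Martin periodinane, CH2Cl2, rt
Reagents that add atoms: none
Why: Dess–Martin oxidation of the remaining secondary alcohol should proceed under neutral conditions that leave the iodoalkene and the C5 stereocentre untouched.

Step 5
Reactants: 7 (3aS,7aR)-4-iodo-7a-methyl-2,3,3a,6,7,7a-hexahydro-1H-inden-1-one
Product: 8 trimethylsilyl enol ether of 7 (C18=C7 enol ether)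
Conditions: TMSOTf, Et3N, CH2Cl2, 0 °C
Reagents that add atoms: trimethylsilyl triflate, C[Si](C)(C)OS(=O)(=O)C(F)(F)F
Why: Soft enolisation with a silyl triflate and an amine base can only give the C18=C7 enol ether, because the other α-carbon (C4) is quaternary.

Step 6
Reactants: 8 trimethylsilyl enol ether of 7
Product: 10 (1R,2S)-3-iodo-1-methyl-2-(2-oxoethyl)cyclohex-3-ene-1-carboxylic acid, via trimethylsilyl ester aldehyde 9 (not isolated)
Conditions: O3, CH2Cl2/MeOH, −78 °C (Sudan Red 7B as end-point indicator); Me2S, −78 °C → rt; aqueous work-up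
Reagents that add atoms: ozone, [O-][O+]=O
Why: Ozonolysis of the electron-rich silyl enol ether, far faster than attack on the electron-poor iodoalkene, should cut the C18–C7 bond of the temporary five-membered ring so that C18 becomes the carboxyl group on C4 and C7 the aldehyde of the two-carbon arm on C5, with both stereocentres kept.

Step 7
Reactants: 10 (1R,2S)-3-iodo-1-methyl-2-(2-oxoethyl)cyclohex-3-ene-1-carboxylic acid
Product: 11 methyl (1R,2S)-3-iodo-1-methyl-2-(2-oxoethyl)cyclohex-3-ene-1-carboxylate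
Conditions: TMSCHN2, PhMe/MeOH, 0 °C
Reagents that add atoms: (trimethylsilyl)diazomethane, C[Si](C)(C)C=[N+]=[N-]
Why: Esterification with (trimethylsilyl)diazomethane is a neutral O-methylation of the hindered acid that should not touch the aldehyde or the iodoalkene.

Step 8
Reactants: 11 methyl (1R,2S)-3-iodo-1-methyl-2-(2-oxoethyl)cyclohex-3-ene-1-carboxylate
Product: 12 methyl (1R,2S)-2-(2-hydroxyethyl)-3-iodo-1-methylcyclohex-3-ene-1-carboxylate
Conditions: NaBH4, MeOH, −20 °C; neutral work-up, used without delay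
Reagents that add atoms: none
Why: Borohydride reduction should reduce only the aldehyde, the neopentyl-type ester and the iodoalkene being inert.

Step 9
Reactants: 12 methyl (1R,2S)-2-(2-hydroxyethyl)-3-iodo-1-methylcyclohex-3-ene-1-carboxylate
Product: 13 methyl (1R,2S)-3-iodo-1-methyl-2-{2-[(trifluoromethanesulfonyl)oxy]ethyl}cyclohex-3-ene-1-carboxylate
Conditions: Tf2O, 2,6-lutidine, CH2Cl2, −78 °C; cold filtration, used at once
Reagents that add atoms: triflic anhydride, O=S(=O)(OS(=O)(=O)C(F)(F)F)C(F)(F)F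
Why: Sulfonylation of the primary alcohol at low temperature should give the primary triflate, an electrophile reactive enough for an imide enolate at −78 °C.

Step 10
Reactants: 13 methyl (1R,2S)-3-iodo-1-methyl-2-{2-[(trifluoromethanesulfonyl)oxy]ethyl}cyclohex-3-ene-1-carboxylate; 14 (S)-4-benzyl-3-propanoyl-1,3-oxazolidin-2-one
Product: 16 methyl (1R,2S)-2-{(3R)-4-[(4S)-4-benzyl-2-oxo-1,3-oxazolidin-3-yl]-3-methyl-4-oxobutyl}-3-iodo-1-methylcyclohex-3-ene-1-carboxylate, via sodium enolate 15 (not isolated)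
Conditions: 14, NaN(SiMe3)2, THF, −78 °C; then 13, −78 → −40 °C
Reagents that add atoms: none
Why: Evans auxiliary alkylation: the chelated (Z)-sodium enolate 15 should be alkylated on the face opposite the benzyl group, which sets C8 as (R), the future α-methyl centre of ring B.

Step 11
Reactants: 16 methyl (1R,2S)-2-{(3R)-4-[(4S)-4-benzyl-2-oxo-1,3-oxazolidin-3-yl]-3-methyl-4-oxobutyl}-3-iodo-1-methylcyclohex-3-ene-1-carboxylate
Product: 17 methyl (1R,2S)-3-iodo-2-{(3R)-4-[methoxy(methyl)amino]-3-methyl-4-oxobutyl}-1-methylcyclohex-3-ene-1-carboxylate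
Conditions: MeNH(OMe)·HCl, AlMe3, CH2Cl2, −15 → 0 °C
Reagents that add atoms: N,O-dimethylhydroxylamine hydrochloride, CNOC.Cl
Why: Aluminium amide aminolysis (Weinreb amide formation) should cleave the exocyclic imide carbonyl in preference to the hindered methyl ester and releases the auxiliary without touching C8.

Step 12
Reactants: 18 4-(benzyloxy)but-1-yne
Product: 21 (E)-5-(benzyloxy)-3-methylpent-2-en-1-ol, via alkenylalane 19 (not isolated), via lithium aluminate 20 (not isolated)
Conditions: AlMe3, Cp2ZrCl2 (cat.), CH2Cl2, 0 °C → rt; n-BuLi, THF, −78 °C; (CH2O)n, rt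
Reagents that add atoms: trimethylaluminium, C[Al](C)C; paraformaldehyde (as formaldehyde), C=O
Why: Zirconium-catalysed carboalumination adds methyl and aluminium syn across the terminal alkyne (methyl to the internal carbon), and the aluminate is hydroxymethylated with retention, which fixes the (E)-trisubstituted allylic alcohol.

Step 13
Reactants: 21 (E)-5-(benzyloxy)-3-methylpent-2-en-1-ol
Product: 22 [(2S,3S)-3-[2-(benzyloxy)ethyl]-3-methyloxiran-2-yl]methanol
Conditions: Ti(OiPr)4, L-(+)-diethyl tartrate, t-BuOOH, 4 Å molecular sieves, CH2Cl2, −20 °C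
Reagents that add atoms: tert-butyl hydroperoxide, CC(C)(C)OO
Why: Sharpless asymmetric epoxidation with L-(+)-diethyl tartrate should give the (2S,3S)-epoxy alcohol, the facial sense being that established for (E)-3-methylalk-2-en-1-ols.

Step 14
Reactants: 22 [(2S,3S)-3-[2-(benzyloxy)ethyl]-3-methyloxiran-2-yl]methanol
Product: 24 (2R,3S)-5-(benzyloxy)-3-methylpentane-1,2,3-triol, via terminal epoxide 23 (not isolated)
Conditions: NaOH (0.5 M aq.), t-BuOH, 75 °C
Reagents that add atoms: water, O
Why: Payne rearrangement followed by hydroxide opening of terminal epoxide 23 at its primary carbon amounts to inversion at C14 and retention at C13 (attack at the tertiary carbon is excluded under basic conditions), which gives the required 13S,14R triol.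

Step 15
Reactants: 24 (2R,3S)-5-(benzyloxy)-3-methylpentane-1,2,3-triol
Product: 25 (2S)-4-(benzyloxy)-2-[(4R)-2,2-dimethyl-1,3-dioxolan-4-yl]butan-2-ol
Conditions: 2-methoxypropene, PPTS (cat.), CH2Cl2, 0 °C
Reagents that add atoms: 2-methoxypropene, COC(C)=C
Why: Kinetic acetalisation should engage the primary and secondary hydroxyls (terminal dioxolane) and leave the hindered tertiary hydroxyl free.

Step 16
Reactants: 25 (2S)-4-(benzyloxy)-2-[(4R)-2,2-dimethyl-1,3-dioxolan-4-yl]butan-2-ol
Product: 26 triethylsilyl ether of 25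
Conditions: Et3SiOTf, 2,6-lutidine, CH2Cl2, −40 → 0 °C
Reagents that add atoms: triethylsilyl triflate, CC[Si](CC)(CC)OS(=O)(=O)C(F)(F)F
Why: Silylation with a silyl triflate and a hindered base is the standard way to protect a tertiary alcohol and should leave the acetonide intact.

Step 17
Reactants: 26 triethylsilyl ether of 25
Product: 27 (3S)-3-[(4R)-2,2-dimethyl-1,3-dioxolan-4-yl]-3-[(triethylsilyl)oxy]butan-1-ol
Conditions: H2 (1 atm), Pd/C, EtOAc, rt
Reagents that add atoms: none
Why: Hydrogenolysis of the benzyl ether in a neutral aprotic solvent should spare the acetonide and the silyl ether.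

Step 18
Reactants: 27 (3S)-3-[(4R)-2,2-dimethyl-1,3-dioxolan-4-yl]-3-[(triethylsilyl)oxy]butan-1-ol
Product: 28 {[(2S)-4-bromo-2-[(4R)-2,2-dimethyl-1,3-dioxolan-4-yl]butan-2-yl]oxy}triethylsilane
Conditions: CBr4, PPh3, CH2Cl2, 0 °C
Reagents that add atoms: carbon tetrabromide, BrC(Br)(Br)Br
Why: Appel bromination converts the primary alcohol into the bromide under near-neutral conditions that the acid-labile protecting groups should tolerate.

Step 19
Reactants: 28 {[(2S)-4-bromo-2-[(4R)-2,2-dimethyl-1,3-dioxolan-4-yl]butan-2-yl]oxy}triethylsilane; 17 methyl (1R,2S)-3-iodo-2-{(3R)-4-[methoxy(methyl)amino]-3-methyl-4-oxobutyl}-1-methylcyclohex-3-ene-1-carboxylate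
Product: 30 methyl (1R,2S)-2-{(3R,7S)-7-[(4R)-2,2-dimethyl-1,3-dioxolan-4-yl]-3-methyl-4-oxo-7-[(triethylsilyl)oxy]octyl}-3-iodo-1-methylcyclohex-3-ene-1-carboxylate, via Grignard reagent 29 (not isolated)
Conditions: 28, Mg, THF, rt → 40 °C; then 17, THF, −20 → 0 °C; aq. NH4Cl
Reagents that add atoms: none
Why: Weinreb ketone synthesis: Grignard reagent 29 should add once to the amide through the stable chelated tetrahedral intermediate, faster than to the hindered ester and without halogen–metal exchange at the alkenyl iodide at this temperature.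

Step 20
Reactants: 30 methyl (1R,2S)-2-{(3R,7S)-7-[(4R)-2,2-dimethyl-1,3-dioxolan-4-yl]-3-methyl-4-oxo-7-[(triethylsilyl)oxy]octyl}-3-iodo-1-methylcyclohex-3-ene-1-carboxylate
Product: 31 methyl (1R,2S)-2-{(3R,7S)-7-[(4R)-2,2-dimethyl-1,3-dioxolan-4-yl]-3-methyl-4-methylidene-7-[(triethylsilyl)oxy]octyl}-3-iodo-1-methylcyclohex-3-ene-1-carboxylate
Conditions: Tebbe reagent Cp2Ti(μ-Cl)(μ-CH2)AlMe2, pyridine, THF/PhMe, −40 → 0 °C
Reagents that add atoms: Tebbe reagent, C[Al-]1(C)C[Ti]([Cl+]1)(C2C=CC=C2)C3C=CC=C3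
Why: Tebbe methylenation is non-basic, so the C8 stereocentre α to the ketone should not epimerise, and at low temperature the ketone reacts well ahead of the ester.

Step 21
Reactants: 31 methyl (1R,2S)-2-{(3R,7S)-7-[(4R)-2,2-dimethyl-1,3-dioxolan-4-yl]-3-methyl-4-methylidene-7-[(triethylsilyl)oxy]octyl}-3-iodo-1-methylcyclohex-3-ene-1-carboxylate
Product: 34 methyl (4R,5R,8R,9S,13S,14R)-14,15-(isopropylidenedioxy)-13-[(triethylsilyl)oxy]halim-1(10)-en-18-oate, via alkenylpalladium iodide 32 (not isolated), via neopentylpalladium iodide 33 (not isolated)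
Conditions: Pd(OAc)2 (10 mol %), PPh3 (25 mol %), HCO2Na, n-Bu4NCl, DMF, 80 °C
Reagents that add atoms: none
Why: Oxidative addition of zerovalent palladium into the C10–I bond gives alkenylpalladium 32, which inserts the C9=C20 alkene by 6-exo-trig syn-carbopalladation (C10–C9 bond, closing ring B) to give the neopentyl-type alkylpalladium 33; this has no β-hydrogen and is intercepted by formate (decarboxylation to a palladium hydride, then C20–H reductive elimination), so C20 ends as the methyl on C9. The closest known reaction type is the reductive Heck (hydride-capture) cyclisation of alkenyl and aryl halides onto 1,1-disubstituted alkenes to build methyl-bearing quaternary carbons. The new stereocentre C9 is controlled by C5 and C8: the tether leaves C5 on the β-face, so C9 must reach C10 from that face with palladium on the α-face next to H5, and the four-centre insertion geometry keeps the C9=C20 bond eclipsed with the C10–Pd bond, perpendicular to the plane of the C1=C10 alkene. In the resulting chair-like transition state H5 is axial, the C8 methyl equatorial, C20 becomes the axial α-methyl and the C11 chain the equatorial β-substituent. The step needs 6-exo over 7-endo closure (secured by the eclipsed geometry and ring size), insertion ahead of direct reduction of 32 (favoured by the unstrained intramolecular closure and sparingly soluble formate) and retention of the C1=C10 alkene, which is the alkenyl unit itself and is not inserted.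

Step 22
Reactants: 34 methyl (4R,5R,8R,9S,13S,14R)-14,15-(isopropylidenedioxy)-13-[(triethylsilyl)oxy]halim-1(10)-en-18-oate
Product: 35 methyl (4R,5R,8R,9S,13S,14R)-13,14,15-trihydroxyhalim-1(10)-en-18-oate
Conditions: AcOH/THF/H2O (3:1:1), 45 °C
Reagents that add atoms: none
Why: Mild aqueous acid should hydrolyse the acetonide and the tertiary silyl ether (acetal hydrolysis and protodesilylation) without protonating the trisubstituted alkene.

Step 23
Reactants: 35 methyl (4R,5R,8R,9S,13S,14R)-13,14,15-trihydroxyhalim-1(10)-en-18-oate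
Product: 36 methyl (4R,5R,8R,9S,13S,14R)-14,15-diacetoxy-13-hydroxyhalim-1(10)-en-18-oate (target)
Conditions: Ac2O, pyridine, DMAP (cat.), CH2Cl2, 0 °C → rt
Reagents that add atoms: acetic anhydride, CC(=O)OC(C)=O
Why: Acylation should take place at the primary and secondary hydroxyls only, the tertiary C13 hydroxyl being too hindered under these conditions.

**Compound list**

1 | (R)-(−)-Hajos–Parrish ketone, (7aR)-7a-methyl-2,3,7,7a-tetrahydro-1H-indene-1,5(6H)-dione | C[C@@]12CCC(=O)C=C1CCC2=O | starting material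
2 | (7aR)-4-iodo-7a-methyl-2,3,7,7a-tetrahydro-1H-indene-1,5(6H)-dione | C[C@@]12CCC(=O)C(I)=C1CCC2=O | intermediate
3 | (1R,5R,7aR)-4-iodo-7a-methyl-2,3,5,6,7,7a-hexahydro-1H-indene-1,5-diol (both hydroxyls cis to the methyl) | C[C@@]12CC[C@@H](O)C(I)=C1CC[C@H]2O | intermediate
4 | Mitsunobu adduct, N-alkyl-N-(2-nitrobenzenesulfonyl)hydrazine with nitrogen on the α-face of C1 | C[C@@]12CC[C@H](N(N)S(=O)(=O)c3ccccc3[N+](=O)[O-])C(I)=C1CC[C@H]2O | intermediate
5 | allylic diazene (α-N=NH at C1) | C[C@@]12CC[C@H](N=N)C(I)=C1CC[C@H]2O | intermediate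
6 | (1R,3aS,7aR)-4-iodo-7a-methyl-2,3,3a,6,7,7a-hexahydro-1H-inden-1-ol (trans-fused) | C[C@@]12CCC=C(I)[C@H]1CC[C@H]2O | intermediate
7 | (3aS,7aR)-4-iodo-7a-methyl-2,3,3a,6,7,7a-hexahydro-1H-inden-1-one | C[C@@]12CCC=C(I)[C@H]1CCC2=O | intermediate
8 | trimethylsilyl enol ether of 7 | C[C@@]12CCC=C(I)[C@H]1CC=C2O[Si](C)(C)C | intermediate
9 | trimethylsilyl (1R,2S)-3-iodo-1-methyl-2-(2-oxoethyl)cyclohex-3-ene-1-carboxylate | C[Si](C)(C)OC(=O)[C@]1(C)CCC=C(I)[C@H]1CC=O | intermediate
10 | (1R,2S)-3-iodo-1-methyl-2-(2-oxoethyl)cyclohex-3-ene-1-carboxylic acid | OC(=O)[C@]1(C)CCC=C(I)[C@H]1CC=O | intermediate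
11 | methyl (1R,2S)-3-iodo-1-methyl-2-(2-oxoethyl)cyclohex-3-ene-1-carboxylate | COC(=O)[C@]1(C)CCC=C(I)[C@H]1CC=O | intermediate
12 | methyl (1R,2S)-2-(2-hydroxyethyl)-3-iodo-1-methylcyclohex-3-ene-1-carboxylate | COC(=O)[C@]1(C)CCC=C(I)[C@H]1CCO | intermediate
13 | methyl (1R,2S)-3-iodo-1-methyl-2-{2-[(trifluoromethanesulfonyl)oxy]ethyl}cyclohex-3-ene-1-carboxylate | COC(=O)[C@]1(C)CCC=C(I)[C@H]1CCOS(=O)(=O)C(F)(F)F | intermediate
14 | (S)-4-benzyl-3-propanoyl-1,3-oxazolidin-2-one | CCC(=O)N1[C@@H](Cc2ccccc2)COC1=O | starting material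
15 | sodium (Z)-enolate of 14 | C/C=C(\[O-])N1[C@@H](Cc2ccccc2)COC1=O.[Na+] | intermediate
16 | methyl (1R,2S)-2-{(3R)-4-[(4S)-4-benzyl-2-oxo-1,3-oxazolidin-3-yl]-3-methyl-4-oxobutyl}-3-iodo-1-methylcyclohex-3-ene-1-carboxylate | COC(=O)[C@]1(C)CCC=C(I)[C@H]1CC[C@@H](C)C(=O)N2[C@@H](Cc3ccccc3)COC2=O | intermediate
17 | methyl (1R,2S)-3-iodo-2-{(3R)-4-[methoxy(methyl)amino]-3-methyl-4-oxobutyl}-1-methylcyclohex-3-ene-1-carboxylate | COC(=O)[C@]1(C)CCC=C(I)[C@H]1CC[C@@H](C)C(=O)N(C)OC | intermediate
18 | 4-(benzyloxy)but-1-yne | C#CCCOCc1ccccc1 | starting material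
19 | (E)-[4-(benzyloxy)-2-methylbut-1-enyl]dimethylalane | C[Al](C)/C=C(\C)CCOCc1ccccc1 | intermediate
20 | lithium (E)-[4-(benzyloxy)-2-methylbut-1-enyl](butyl)dimethylaluminate | [Li+].CCCC[Al-](C)(C)/C=C(\C)CCOCc1ccccc1 | intermediate
21 | (E)-5-(benzyloxy)-3-methylpent-2-en-1-ol | OC/C=C(\C)CCOCc1ccccc1 | intermediate
22 | [(2S,3S)-3-[2-(benzyloxy)ethyl]-3-methyloxiran-2-yl]methanol | OC[C@@H]1O[C@@]1(C)CCOCc2ccccc2 | intermediate
23 | (2S)-4-(benzyloxy)-2-[(2R)-oxiran-2-yl]butan-2-ol | C1O[C@H]1[C@@](C)(O)CCOCc2ccccc2 | intermediate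
24 | (2R,3S)-5-(benzyloxy)-3-methylpentane-1,2,3-triol | OC[C@@H](O)[C@@](C)(O)CCOCc1ccccc1 | intermediate
25 | (2S)-4-(benzyloxy)-2-[(4R)-2,2-dimethyl-1,3-dioxolan-4-yl]butan-2-ol | CC1(C)OC[C@@H](O1)[C@@](C)(O)CCOCc2ccccc2 | intermediate
26 | triethylsilyl ether of 25 | CC1(C)OC[C@@H](O1)[C@@](C)(O[Si](CC)(CC)CC)CCOCc2ccccc2 | intermediate
27 | (3S)-3-[(4R)-2,2-dimethyl-1,3-dioxolan-4-yl]-3-[(triethylsilyl)oxy]butan-1-ol | CC1(C)OC[C@@H](O1)[C@@](C)(O[Si](CC)(CC)CC)CCO | intermediate
28 | {[(2S)-4-bromo-2-[(4R)-2,2-dimethyl-1,3-dioxolan-4-yl]butan-2-yl]oxy}triethylsilane | CC1(C)OC[C@@H](O1)[C@@](C)(O[Si](CC)(CC)CC)CCBr | intermediate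
29 | Grignard reagent from 28 | CC1(C)OC[C@@H](O1)[C@@](C)(O[Si](CC)(CC)CC)CC[Mg]Br | intermediate
30 | methyl (1R,2S)-2-{(3R,7S)-7-[(4R)-2,2-dimethyl-1,3-dioxolan-4-yl]-3-methyl-4-oxo-7-[(triethylsilyl)oxy]octyl}-3-iodo-1-methylcyclohex-3-ene-1-carboxylate (C9 ketone) | COC(=O)[C@]1(C)CCC=C(I)[C@H]1CC[C@@H](C)C(=O)CC[C@](C)(O[Si](CC)(CC)CC)[C@H]2COC(C)(C)O2 | intermediate
31 | methyl (1R,2S)-2-{(3R,7S)-7-[(4R)-2,2-dimethyl-1,3-dioxolan-4-yl]-3-methyl-4-methylidene-7-[(triethylsilyl)oxy]octyl}-3-iodo-1-methylcyclohex-3-ene-1-carboxylate (C9=C20 alkene) | COC(=O)[C@]1(C)CCC=C(I)[C@H]1CC[C@@H](C)C(=C)CC[C@](C)(O[Si](CC)(CC)CC)[C@H]2COC(C)(C)O2 | intermediate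
32 | alkenylpalladium iodide from oxidative addition of 31 (divalent palladium, two PPh3) | COC(=O)[C@]1(C)CCC=C([Pd-2](I)([P+](c2ccccc2)(c2ccccc2)c2ccccc2)[P+](c2ccccc2)(c2ccccc2)c2ccccc2)[C@H]1CC[C@@H](C)C(=C)CC[C@](C)(O[Si](CC)(CC)CC)[C@H]3COC(C)(C)O3 | intermediate
33 | neopentyl-type alkylpalladium iodide after C9–C10 bond formation (divalent palladium on C20, two PPh3) | COC(=O)[C@]1(C)CCC=C2[C@H]1CC[C@@H](C)[C@]2(C[Pd-2](I)([P+](c3ccccc3)(c3ccccc3)c3ccccc3)[P+](c3ccccc3)(c3ccccc3)c3ccccc3)CC[C@](C)(O[Si](CC)(CC)CC)[C@H]4COC(C)(C)O4 | intermediate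
34 | methyl (4R,5R,8R,9S,13S,14R)-14,15-(isopropylidenedioxy)-13-[(triethylsilyl)oxy]halim-1(10)-en-18-oate | COC(=O)[C@]1(C)CCC=C2[C@H]1CC[C@@H](C)[C@]2(C)CC[C@](C)(O[Si](CC)(CC)CC)[C@H]3COC(C)(C)O3 | intermediate
35 | methyl (4R,5R,8R,9S,13S,14R)-13,14,15-trihydroxyhalim-1(10)-en-18-oate | COC(=O)[C@]1(C)CCC=C2[C@H]1CC[C@@H](C)[C@]2(C)CC[C@](C)(O)[C@@H](CO)O | intermediate
36 | methyl (4R,5R,8R,9S,13S,14R)-14,15-diacetoxy-13-hydroxyhalim-1(10)-en-18-oate | COC(=O)[C@]1(C)CCC=C2[C@H]1CC[C@@H](C)[C@]2(C)CC[C@](C)(O)[C@@H](COC(C)=O)OC(C)=O | target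

**Step count**

Total step count: 23. Longest linear sequence: 16 (steps 1–11 and 19–23).

**Steps most likely to fail, with fallbacks**

1. Step 21 (reductive Heck cyclisation). What may go wrong: hydride transfer from formate to alkenylpalladium 32 before insertion, so that iodine is lost without ring closure; 3-exo carbopalladation of 33 onto the C1=C10 alkene; or insufficient facial discrimination at C9. The fallback sets out from ketone 30 and returns at 34. Intramolecular Nozaki–Hiyama–Kishi addition of the alkenyl iodide to the C9 ketone (CrCl2, NiCl2 cat., DMF) closes ring B as the tertiary allylic alcohol F1; either C9 epimer serves. Pyridinium chlorochromate C5H5NH[CrO3Cl] then effects the Babler–Dauben oxidative 1,3-transposition to the C1 ketone with a C9=C10 alkene, enone F2. Luche reduction should give the 1β-allylic alcohol F3 (hydride from the α-face as in step 2), which is acylated with picolinoyl chloride to the picolinate F4. MeMgBr with CuBr·SMe2 then delivers methyl to C9 in an anti-SN2′ substitution, on the α-face opposite the β-picolinate, which re-forms the C1=C10 alkene and gives 34.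

2. Step 3 (reductive transposition). What may go wrong: slow Mitsunobu displacement at the carbinol flanked by the iodoalkene, with elimination to a diene or SN2′ attack competing, and erosion of the ring-fusion configuration if step 2 delivers some 1α-alcohol. The fallback sets out from 3 and returns at 6. Selective mesylation of the allylic hydroxyl (MsCl, Et3N, −40 °C) gives the allylic mesylate F5. SN2 displacement with anhydrous hydrazine gives the α-hydrazine F6. Oxidation of F6 with diethyl azodicarboxylate generates the same diazene 5 without a phosphonium intermediate, and 5 collapses to 6.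

3. Step 10, with the hydroxy ester 12 and triflate 13 that feed it. What may go wrong: lactonisation of 12, ionisation of 13 with participation of the ester carbonyl (six-membered lactone), and decomposition of enolate 15 if alkylation is slow. The fallback sets out from aldehyde 11 and returns at 17. Wittig olefination with the stabilised ylide (R)-4-benzyl-3-[(triphenylphosphoranylidene)acetyl]-1,3-oxazolidin-2-one (from the bromoacetyl imide and PPh3) gives the (E)-enoyl imide F7. Conjugate reduction with Stryker's reagent [(Ph3P)CuH]6 gives the saturated imide F8. NaN(SiMe3)2 and MeI (Evans methylation, methyl entering opposite the benzyl group of the (R)-auxiliary) give the (8R)-methyl imide F9, and the conditions of step 11 then give 17.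

Further compounds
F1 | step 21 | 9-hydroxy bicycle from Nozaki–Hiyama–Kishi closure (tertiary allylic alcohol, C9 epimers) | COC(=O)[C@]1(C)CCC=C2[C@H]1CC[C@@H](C)C2(O)CC[C@](C)(O[Si](CC)(CC)CC)[C@H]3COC(C)(C)O3
F2 | step 21 | transposed enone (C1 ketone, C9=C10 alkene) | COC(=O)[C@]1(C)CCC(=O)C2=C(CC[C@](C)(O[Si](CC)(CC)CC)[C@H]3COC(C)(C)O3)[C@H](C)CC[C@@H]12
F3 | step 21 | 1β-allylic alcohol from F2 | COC(=O)[C@]1(C)CC[C@@H](O)C2=C(CC[C@](C)(O[Si](CC)(CC)CC)[C@H]3COC(C)(C)O3)[C@H](C)CC[C@@H]12
F4 | step 21 | picolinate of F3 | COC(=O)[C@]1(C)CC[C@@H](OC(=O)c4ccccn4)C2=C(CC[C@](C)(O[Si](CC)(CC)CC)[C@H]3COC(C)(C)O3)[C@H](C)CC[C@@H]12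
F5 | step 3 | allylic mesylate of 3 | C[C@@]12CC[C@@H](OS(C)(=O)=O)C(I)=C1CC[C@H]2O
F6 | step 3 | allylic hydrazine (nitrogen on the α-face of C1) | C[C@@]12CC[C@H](NN)C(I)=C1CC[C@H]2O
F7 | step 10 | (E)-enoyl imide with the (R)-4-benzyloxazolidinone | COC(=O)[C@]1(C)CCC=C(I)[C@H]1C/C=C/C(=O)N2[C@H](Cc3ccccc3)COC2=O
F8 | step 10 | saturated imide from F7 | COC(=O)[C@]1(C)CCC=C(I)[C@H]1CCCC(=O)N2[C@H](Cc3ccccc3)COC2=O
F9 | step 10 | (8R)-methyl imide with the (R)-4-benzyloxazolidinone | COC(=O)[C@]1(C)CCC=C(I)[C@H]1CC[C@@H](C)C(=O)N2[C@H](Cc3ccccc3)COC2=O
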